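**Strategy.** Atoms follow the C15 chain (C1 alkyne CH, C15 ethyl CH3). The oxocane (O, C7–C13) is made by three-atom ring expansion of an oxolane (O, C10–C13) bearing a vinyl group (C9=C8) on C10 and a diazoacetate (C6, C7) on the C12 oxygen. Copper-carbenoid capture by the ring oxygen gives a bridged oxonium ylide; its [2,3] shift forms C7–C8, closes the (Z)-oxocene and fixes C7 through the lactone tether. Exploited feature: the C7 and C12 substituents sit cis across the oxocane, and the C9=C10 alkene left behind serves for bromolactonisation, which closes the oxolane ring (O, C6–C9).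

Key step: step 6

Remark: the enantiomer of the Shi ketone (made from L-sorbose) is assumed to be available as a catalyst. Because the tether needs the C12 oxygen in the configuration of the final bromide, bromine is introduced at C12 by two successive inversions (steps 8 and 9).

Step 1
Reactants: 1 (3E)-hex-3-en-1-ol
Product: 2 (3E)-hex-3-enal
Conditions: TEMPO (10 mol %), PhI(OAc)2, CH2Cl2, 0 °C to rt; used crude
Reagents that add atoms: none
Why: TEMPO/PhI(OAc)2 oxidation (oxoammonium catalysis) should stop at the aldehyde under near-neutral conditions, so the C12=C13 double bond is not drawn into conjugation.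

Step 2
Reactants: 2 (3E)-hex-3-enal
Product: 3 rac-(5E)-octa-1,5-dien-3-ol
Conditions: CH2=CHMgBr, THF, −78 °C; aq. NH4Cl
Reagents that add atoms: vinylmagnesium bromide C=C[Mg]Br
Why: Grignard 1,2-addition at −78 °C should outrun enolisation of the β,γ-unsaturated aldehyde and creates the C10 carbinol as a racemate that is resolved in step 3.

Step 3
Reactants: 3 rac-(5E)-octa-1,5-dien-3-ol
Product: 4 (3S,5E)-octa-1,5-dien-3-ol
Conditions: Ti(OiPr)4 (10 mol %), D-(−)-diisopropyl tartrate (15 mol %), t-BuOOH (0.6 equiv), 4 Å MS, CH2Cl2, −20 °C, stopped slightly past half conversion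
Reagents that add atoms: none
Why: Sharpless kinetic resolution: with D-(−)-DIPT the (R)-enantiomer of a 1-alken-3-ol is epoxidised much faster, so the (S)-alcohol should be recovered in high enantiomeric purity, and the isolated C12=C13 alkene is inert to the titanium/peroxide system.

Step 4
Reactants: 4 (3S,5E)-octa-1,5-dien-3-ol
Product: 6 (2R,3S,5S)-5-ethenyl-2-ethyloxolan-3-ol, via epoxy alcohol 5 (not isolated)
Conditions: ent-Shi ketone (30 mol %), Oxone (2KHSO5·KHSO4·K2SO4), K2CO3, n-Bu4NHSO4 (cat.), MeCN–CH2(OMe)2/aq. Na2B4O7 buffer, 0 °C; then CSA (10 mol %), CH2Cl2, rt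
Reagents that add atoms: potassium peroxymonosulfate [K+].[O-]S(=O)(=O)OO
Why: Shi epoxidation under reagent control should convert only the trans-disubstituted C12=C13 alkene into the (12S,13S)-epoxide, and acid then triggers 5-endo opening by the C10 hydroxyl at C13 with inversion (oxetane formation at C12 is disfavoured), which sets C13 (R) and leaves the C12 hydroxyl (S) cis to the vinyl group and trans to ethyl.

Step 5
Reactants: 6 (2R,3S,5S)-5-ethenyl-2-ethyloxolan-3-ol
Product: 7 (2R,3S,5S)-5-ethenyl-2-ethyloxolan-3-yl 2-diazoacetate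
Conditions: TsNHN=CHCOCl, PhNMe2, CH2Cl2, 0 °C; then Et3N, 0 °C to rt
Reagents that add atoms: glyoxylic acid chloride p-toluenesulfonylhydrazone Cc1ccc(cc1)S(=O)(=O)NN=CC(Cl)=O
Why: House–Corey–Myers diazoacetylation: O-acylation followed by triethylamine-induced loss of p-toluenesulfinate should give the diazoacetate without touching a stereocentre.

Step 6
Reactants: 7 (2R,3S,5S)-5-ethenyl-2-ethyloxolan-3-yl 2-diazoacetate
Product: 9 (1S,3Z,6S,10R)-10-ethyl-7,9-dioxabicyclo[4.2.2]dec-3-en-8-one, via oxonium ylide 8 (not isolated)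
Conditions: Cu(hfacac)2 (copper bis(hexafluoroacetylacetonate), 5 mol %), ClCH2CH2Cl, reflux, slow addition of 7 (final 0.01 M)
Reagents that add atoms: none
Why: The copper carbenoid generated from the diazoacetate should be captured by the oxolane oxygen lone pair on the face of the C12 ester (O–C7 bond, six-membered ring) to give bridged oxonium ylide 8, whose concerted [2,3]-sigmatropic shift forms C7–C8, breaks O–C10 and moves the double bond to C9=C10. The closest known reaction type is the catalytic oxonium ylide formation/[2,3] rearrangement of α-vinyl cyclic ethers with three-atom ring expansion, established for bridged medium-ring ethers from tethered diazo carbonyl compounds. The 1,4-dioxan-2-one ring closes by carbenoid O-alkylation (six-membered ylide formation), and the oxocene closes through the five-centre [2,3] transition state as a 5→8 ring expansion in which the four-atom bridge allows only the (Z)-alkene. The new stereocentre C7 is fixed as S by the tether, because C6 stays bonded to the C12 oxygen and a bridged lactone can only form with C7–C6 and C12–O cis on the oxocene; the oxolane C10 centre is used up after it has placed the vinyl group on the ester face, and the C13 ethyl group, trans to both, stays off the reacting face. The step needs ylide formation to win over 1,5 C–H insertion at C13–H or C11–H, cyclopropanation of the vinyl group and a [1,2] shift; copper carbenoids favour ether capture over C–H insertion, and the 1,3-cis ester and vinyl groups hold carbenoid carbon, ring oxygen and alkene terminus within a five-atom array.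

Step 7
Reactants: 9 (1S,3Z,6S,10R)-10-ethyl-7,9-dioxabicyclo[4.2.2]dec-3-en-8-one
Product: 11 (1S,3R,4S,6S,7S)-6-bromo-3-ethyl-4-hydroxy-2,8-dioxabicyclo[5.2.1]decan-9-one, via lithium carboxylate 10 (not isolated)
Conditions: LiOH, THF–H2O, 0 °C; then NBS, 0 °C, dark
Reagents that add atoms: lithium hydroxide [Li+].[OH-]; N-bromosuccinimide O=C1CCC(=O)N1Br
Why: Saponification and bromolactonisation: the C6 carboxylate should open the bromonium ion of the (Z)-C9=C10 alkene in the 5-exo mode at C9 from the face on which C7 holds it, with bromine anti at C10, which sets C9 (S) and C10 (S) and closes the oxolane ring as its lactone.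

Step 8
Reactants: 11 (1S,3R,4S,6S,7S)-6-bromo-3-ethyl-4-hydroxy-2,8-dioxabicyclo[5.2.1]decan-9-one
Product: 14 (1S,3R,4R,6S,7S)-6-bromo-3-ethyl-4-hydroxy-2,8-dioxabicyclo[5.2.1]decan-9-one, via triflate 12 (not isolated), via nitrite ester 13 (not isolated)
Conditions: Tf2O, pyridine, CH2Cl2, −20 °C; then n-Bu4NNO2, MeCN, rt; aqueous work-up
Reagents that add atoms: tetrabutylammonium nitrite CCCC[N+](CCCC)(CCCC)CCCC.[O-]N=O
Why: Lattrell–Dax inversion: SN2 displacement of the C12 triflate by nitrite oxygen and hydrolysis of the nitrite ester on work-up should return the C12 alcohol with inverted (R) configuration.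

Step 9
Reactants: 14 (1S,3R,4R,6S,7S)-6-bromo-3-ethyl-4-hydroxy-2,8-dioxabicyclo[5.2.1]decan-9-one
Product: 15 (1S,3R,4S,6S,7S)-4,6-dibromo-3-ethyl-2,8-dioxabicyclo[5.2.1]decan-9-one
Conditions: CBr4, P(n-C8H17)3, toluene, 70 °C
Reagents that add atoms: carbon tetrabromide BrC(Br)(Br)Br
Why: Appel-type bromination (Hooz conditions): SN2 attack of bromide on the alkoxyphosphonium ion should give the C12 bromide with inversion, which is the (S) configuration of the target.

Step 10
Reactants: 15 (1S,3R,4S,6S,7S)-4,6-dibromo-3-ethyl-2,8-dioxabicyclo[5.2.1]decan-9-one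
Product: 16 (1S,3R,4S,6S,7S)-4,6-dibromo-3-ethyl-9-methylidene-2,8-dioxabicyclo[5.2.1]decane
Conditions: Cp2TiMe2, toluene, 70 °C, dark; used crude
Reagents that add atoms: dimethyltitanocene [CH3-].[CH3-].[Ti+4].c1cc[cH-]c1.c1cc[cH-]c1
Why: Petasis methylenation: the titanium methylidene formed on heating converts the lactone carbonyl into the exocyclic enol ether under non-basic conditions that should spare the two secondary bromides and avoid opening the lactone next to the C10 bromide.

Step 11
Reactants: 17 (Z)-1,2-dichloroethene; 18 ethynyltri(propan-2-yl)silane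
Product: 19 (Z)-(4-chlorobut-3-en-1-yn-1-yl)tri(propan-2-yl)silane
Conditions: Pd(PPh3)4 (5 mol %), CuI (10 mol %), n-BuNH2, Et2O, rt, 17 in excess
Reagents that add atoms: none
Why: Sonogashira coupling with excess cis-1,2-dichloroethene should stop at mono-alkynylation and retains the (Z) geometry of the vinyl chloride.

Step 12
Reactants: 16 (1S,3R,4S,6S,7S)-4,6-dibromo-3-ethyl-9-methylidene-2,8-dioxabicyclo[5.2.1]decane; 19 (Z)-(4-chlorobut-3-en-1-yn-1-yl)tri(propan-2-yl)silane
Product: 21 {(3Z)-5-[(1S,3R,4S,6S,7S,9S)-4,6-dibromo-3-ethyl-2,8-dioxabicyclo[5.2.1]decan-9-yl]pent-3-en-1-yn-1-yl}tri(propan-2-yl)silane, via alkylborane 20 (not isolated)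
Conditions: 9-BBN, THF, 0 °C to rt; then 19, Pd(OAc)2 (5 mol %), SPhos (10 mol %), aq. K3PO4, THF, rt
Reagents that add atoms: none
Why: Hydroboration of the exocyclic enol ether places boron on C5 and delivers hydrogen to C6 from the face opposite the five-atom bridge (ring oxygen and C10–C13), which sets C6 (S), and B-alkyl Suzuki–Miyaura coupling with the activated (Z)-vinyl chloride should proceed with retention of the olefin geometry.

Step 13
Reactants: 21 {(3Z)-5-[(1S,3R,4S,6S,7S,9S)-4,6-dibromo-3-ethyl-2,8-dioxabicyclo[5.2.1]decan-9-yl]pent-3-en-1-yn-1-yl}tri(propan-2-yl)silane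
Product: 22 (1S,3R,4S,6S,7S,9S)-4,6-dibromo-3-ethyl-9-[(2Z)-pent-2-en-4-yn-1-yl]-2,8-dioxabicyclo[5.2.1]decane
Conditions: TBAF, THF, 0 °C
Reagents that add atoms: none
Why: Fluoride-induced cleavage of the alkynyl C–Si bond should release the terminal alkyne without affecting the secondary bromides at 0 °C.

**Compound list**

1 | (3E)-hex-3-en-1-ol | CC/C=C/CCO | starting material
2 | (3E)-hex-3-enal | CC/C=C/CC=O | intermediate
3 | rac-(5E)-octa-1,5-dien-3-ol | CC/C=C/CC(O)C=C | intermediate
4 | (3S,5E)-octa-1,5-dien-3-ol | C=C[C@@H](O)C/C=C/CC | intermediate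
5 | (2S)-1-[(2S,3S)-3-ethyloxiran-2-yl]but-3-en-2-ol | C=C[C@@H](O)C[C@@H]1O[C@H]1CC | intermediate
6 | (2R,3S,5S)-5-ethenyl-2-ethyloxolan-3-ol | CC[C@H]1O[C@H](C=C)C[C@@H]1O | intermediate
7 | (2R,3S,5S)-5-ethenyl-2-ethyloxolan-3-yl 2-diazoacetate | CC[C@H]1O[C@H](C=C)C[C@@H]1OC(=O)C=[N+]=[N-] | intermediate
8 | bridged bicyclic oxonium ylide (ring oxygen bonded to C7, C10 and C13) | CC[C@H]1[O+]2[C@H](C=C)C[C@@H]1OC(=O)[CH-]2 | intermediate
9 | (1S,3Z,6S,10R)-10-ethyl-7,9-dioxabicyclo[4.2.2]dec-3-en-8-one | CC[C@H]1O[C@H]2C/C=C\C[C@@H]1OC2=O | intermediate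
10 | lithium (2S,4Z,7S,8R)-8-ethyl-7-hydroxy-3,6,7,8-tetrahydro-2H-oxocine-2-carboxylate | CC[C@H]1O[C@H](C(=O)[O-])C/C=C\C[C@@H]1O.[Li+] | intermediate
11 | (1S,3R,4S,6S,7S)-6-bromo-3-ethyl-4-hydroxy-2,8-dioxabicyclo[5.2.1]decan-9-one | O=C1O[C@H]2C[C@@H]1O[C@H](CC)[C@@H](O)C[C@@H]2Br | intermediate
12 | (1S,3R,4S,6S,7S)-6-bromo-3-ethyl-9-oxo-2,8-dioxabicyclo[5.2.1]decan-4-yl trifluoromethanesulfonate | O=C1O[C@H]2C[C@@H]1O[C@H](CC)[C@@H](OS(=O)(=O)C(F)(F)F)C[C@@H]2Br | intermediate
13 | (1S,3R,4R,6S,7S)-6-bromo-3-ethyl-9-oxo-2,8-dioxabicyclo[5.2.1]decan-4-yl nitrite | O=C1O[C@H]2C[C@@H]1O[C@H](CC)[C@H](ON=O)C[C@@H]2Br | intermediate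
14 | (1S,3R,4R,6S,7S)-6-bromo-3-ethyl-4-hydroxy-2,8-dioxabicyclo[5.2.1]decan-9-one | O=C1O[C@H]2C[C@@H]1O[C@H](CC)[C@H](O)C[C@@H]2Br | intermediate
15 | (1S,3R,4S,6S,7S)-4,6-dibromo-3-ethyl-2,8-dioxabicyclo[5.2.1]decan-9-one | O=C1O[C@H]2C[C@@H]1O[C@H](CC)[C@@H](Br)C[C@@H]2Br | intermediate
16 | (1S,3R,4S,6S,7S)-4,6-dibromo-3-ethyl-9-methylidene-2,8-dioxabicyclo[5.2.1]decane | C=C1O[C@H]2C[C@@H]1O[C@H](CC)[C@@H](Br)C[C@@H]2Br | intermediate
17 | (Z)-1,2-dichloroethene | Cl/C=C\Cl | starting material
18 | ethynyltri(propan-2-yl)silane | C#C[Si](C(C)C)(C(C)C)C(C)C | starting material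
19 | (Z)-(4-chlorobut-3-en-1-yn-1-yl)tri(propan-2-yl)silane | Cl/C=C\C#C[Si](C(C)C)(C(C)C)C(C)C | intermediate
20 | 9-{[(1S,3R,4S,6S,7S,9S)-4,6-dibromo-3-ethyl-2,8-dioxabicyclo[5.2.1]decan-9-yl]methyl}-9-borabicyclo[3.3.1]nonane | C(B1C2CCCC1CCC2)[C@@H]3O[C@H]4C[C@@H]3O[C@H](CC)[C@@H](Br)C[C@@H]4Br | intermediate
21 | {(3Z)-5-[(1S,3R,4S,6S,7S,9S)-4,6-dibromo-3-ethyl-2,8-dioxabicyclo[5.2.1]decan-9-yl]pent-3-en-1-yn-1-yl}tri(propan-2-yl)silane | CC(C)[Si](C#C/C=C\C[C@@H]1O[C@H]2C[C@@H]1O[C@H](CC)[C@@H](Br)C[C@@H]2Br)(C(C)C)C(C)C | intermediate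
22 | (1S,3R,4S,6S,7S,9S)-4,6-dibromo-3-ethyl-9-[(2Z)-pent-2-en-4-yn-1-yl]-2,8-dioxabicyclo[5.2.1]decane | C#C/C=C\C[C@@H]1O[C@H]2C[C@@H]1O[C@H](CC)[C@@H](Br)C[C@@H]2Br | target

**Step count.** Total: 13 steps. Longest linear sequence: 12 steps (steps 1–10, 12, 13); step 11 makes the side-chain fragment.

**Steps most likely to fail**

1. Step 6. The tethered carbenoid may be diverted before it reaches the ring oxygen (insertion into the C13–H or C11–H bond, cyclopropanation of the vinyl group, dimerisation), or the strained bridged ylide may rearrange by a [1,2] shift. The fallback sets out from 6 and returns at 9; it replaces tethered delivery by an intermolecular ring expansion whose C7 configuration is corrected thermodynamically. Acetylation of 6 (Ac2O, pyridine) gives the acetate F1. Ylide formation with methyl diazoacetate and Rh2(OAc)4 (dirhodium tetraacetate; slow addition, excess diazo ester) should expand the oxolane to the oxocene ester F2 as a mixture of C7 epimers. K2CO3 in MeOH removes the acetate to give the hydroxy ester F3. DBU in toluene at 80 °C equilibrates C7, and because only the (7S) epimer can lactonise onto the C12 hydroxyl, the mixture should drain into 9.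

2. Step 8. Backside attack of nitrite at C12 is hindered by the cis ethyl group on C13, and the triflate may instead eliminate or be displaced by the neighbouring ring oxygen with ring contraction. The fallback sets out from 11 and returns at 14; it replaces substitution by a redox inversion. Oxidation with Dess–Martin periodinane gives the ketone F4, and reduction with NaBH4/CeCl3 in MeOH at −78 °C should deliver hydride from the face away from the C13 ethyl group and the C10 bromine, giving 14.

3. Step 12. The sequence may fail through protonolysis or β-elimination of the β-alkoxy alkylborane, sluggish oxidative addition of the vinyl chloride, or base-induced loss of HBr during the coupling. The fallback sets out from 15 and returns at 21; it builds the side chain by carbonyl addition and olefination instead of cross-coupling. Allylmagnesium bromide in THF at −78 °C (acetic acid quench at −78 °C) gives the hemiketal F5. Et3SiH with BF3·OEt2 should reduce the derived oxocarbenium ion from the face opposite the five-atom bridge to the C-allyl compound F6. Ozonolysis (O3, then PPh3) gives the aldehyde F7, and Peterson olefination with lithiated 1,3-bis(triisopropylsilyl)propyne should give the (Z)-enyne 21.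

Further compounds
F1 | step 6 | (2R,3S,5S)-5-ethenyl-2-ethyloxolan-3-yl acetate | CC[C@H]1O[C@H](C=C)C[C@@H]1OC(C)=O
F2 | step 6 | methyl (4Z,7S,8R)-7-(acetyloxy)-8-ethyl-3,6,7,8-tetrahydro-2H-oxocine-2-carboxylate (C2 epimers) | CC[C@H]1OC(C(=O)OC)C/C=C\C[C@@H]1OC(C)=O
F3 | step 6 | methyl (4Z,7S,8R)-8-ethyl-7-hydroxy-3,6,7,8-tetrahydro-2H-oxocine-2-carboxylate (C2 epimers) | CC[C@H]1OC(C(=O)OC)C/C=C\C[C@@H]1O
F4 | step 8 | (1S,3R,6S,7S)-6-bromo-3-ethyl-2,8-dioxabicyclo[5.2.1]decane-4,9-dione | O=C1O[C@H]2C[C@@H]1O[C@H](CC)C(=O)C[C@@H]2Br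
F5 | step 12 | (1S,3R,4S,6S,7S)-4,6-dibromo-3-ethyl-9-(prop-2-en-1-yl)-2,8-dioxabicyclo[5.2.1]decan-9-ol (anomers) | C=CCC1(O)O[C@H]2C[C@@H]1O[C@H](CC)[C@@H](Br)C[C@@H]2Br
F6 | step 12 | (1S,3R,4S,6S,7S,9S)-4,6-dibromo-3-ethyl-9-(prop-2-en-1-yl)-2,8-dioxabicyclo[5.2.1]decane | C=CC[C@@H]1O[C@H]2C[C@@H]1O[C@H](CC)[C@@H](Br)C[C@@H]2Br
F7 | step 12 | 2-[(1S,3R,4S,6S,7S,9S)-4,6-dibromo-3-ethyl-2,8-dioxabicyclo[5.2.1]decan-9-yl]acetaldehyde | O=CC[C@@H]1O[C@H]2C[C@@H]1O[C@H](CC)[C@@H](Br)C[C@@H]2Br
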